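Counting reagent is the easy step. These are the flasks, the readings and the questions:

| flask | starting material | reagent | protic impurity | remark | time |
|---|---|---|---|---|---|
| north-west | 5.0 × 10⁻⁴ M | 0.90 equiv | 0.050 mM | run made earlier |  |
| south-west | 5.0 × 10⁻⁴ M | 0.45 equiv | 0.050 mM | run made earlier |  |
| west | 5.0 × 10⁻⁴ M | 0.68 equiv | 0.050 mM | run made earlier |  |
| dusk | 5.0 × 10⁻⁴ M | 0.900 equiv | 0.0500 mM | a closed flask charged with all of it at once and left for 3.0 min | 3.0 min |
| winter | 5.0 × 10⁻⁴ M | 0.900 equiv | 0.0500 mM | one stirred flow tank at steady state, fed with the mixture as stated, mean residence time 3.0 min |  |
| spring | 5.0 × 10⁻⁴ M | 0.900 equiv | 0.0500 mM | plug flow through a tube for 3.0 min, no back-mixing | 3.0 min |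
| midnight | 5.0 × 10⁻⁴ M | 0.900 equiv (fed, over 3.00 min) | 0.0500 mM | all but reagent at the start; reagent goes in evenly over 3.00 min, the run ends at 3.0 min | 3.0 min |

- north-west (time / s: target / %, side product / %): 10.0: 43, 1; 15.0: 48, 0; 30.0: 52, 7; 50.0: 55, 9; 60.0: 58, 8; 80.0: 58, 9; 120: 59, 9
- south-west (time / s: target / %, side product / %): 10.0: 26, 1; 15.0: 29, 2; 30.0: 30, 4; 50.0: 33, 3; 60.0: 31, 4; 80.0: 31, 2; 120: 31, 1
- west (time / s: target / %, side product / %): 15.0: 40, 3; 30.0: 42, 3; 50.0: 45, 2; 60.0: 48, 3; 80.0: 44, 3; 90.0: 45, 2; 120: 48, 5

(each reading ± 1.5 percentage points)

- the stated concentrations are those of everything mixed, before any reaction; amounts are the same in each set-up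
- the numbers in the tables scatter with a standard deviation of 1.5 percentage points
- the feed brings no volume worth counting
- the earlier runs were made in a closed, stirred flask

1. the set-up with the highest share of target in all that became target or side product, at the outlet or at the end ("none" if the first two lie within 2 percentage points) (dusk / winter / spring / midnight / none)
2. share of target in all that became target or side product, at the outlet or at the end, dusk
3. share of target in all that became target or side product, at the outlet or at the end, winter
4. share of target in all that became target or side product, at the outlet or at the end, spring
5. share of target in all that became target or side product, at the outlet or at the end, midnight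

Take the share of target in target plus side product (the selectivity) over the last 3 readings of each earlier run. As readings, it is 93.0% in the south-west run, 93.2% in the west run and 87.1% in the north-west run. With each reading scattering by 1.5 percentage points, the south-west and west shares can't be told apart, so these readings show neither a level stretch nor a bend; the north-west share is lower. The step from 0.68 equiv to 0.90 equiv costs 0.279 of share per equivalent, as read from these scattered shares: this is the price of late reagent, the share lost for each further equivalent spent.

Two chemists dispute the set-ups. The first counts the charge: each holds 0.900 equiv, so she expects dusk, spring and midnight all near 87.1%.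

The second counts what has been spent. In the north-west run, the gap of target to its last reading shrinks between 10.0 s and 30.0 s with a tail life of 24.2 s, far shorter than the 3.0 min of dusk and spring, so for those two she agrees. But midnight takes reagent until its last moment, and she counts what arrived within one tail life of the end as unspent: 13.4% of the charge. That leaves 0.779 equiv spent, and the price gives 90.4%.

This is my reckoning too. The winter tank mixes feed into finished liquor, so I take no number for it from the price.

The forecast, on the second chemist's side, gives dusk 87%, winter 78%, spring 87% and midnight 89.3%, with midnight best, holding that “about 0.1 equiv of reagent remains unreacted at 3 min”.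

The simulation gives dusk 87.3%, winter 84.1%, spring 87.3% and midnight 90.2%; best is midnight.

    starting material + reagent → target (k = 330 L mol⁻¹ s⁻¹)
    starting material + reagent → intermediate A (k = 130 L mol⁻¹ s⁻¹)
    reagent + intermediate A → intermediate B (k = 190 L mol⁻¹ s⁻¹)
    intermediate B → intermediate C (k = 0.0260 s⁻¹)
    intermediate C ⇌ intermediate D (K = 0.970, k = 0.0440 s⁻¹)
    intermediate B → side product (k = 0.140 s⁻¹)
    starting material + protic impurity → quenched substrate (k = 2400 L mol⁻¹ s⁻¹)

The first chemist holds the long wait: midnight left to 30.0 min gives 87.2%, level with dusk. At 3.00 min in midnight, the half-life of reagent by the target step alone is 0.44 min, shorter than the 3.00 min feed, yet 9.2% of the reagent still stands. The price on what midnight really spent gives 89.4%. On the neighbouring midnight flask with 1.50 equiv, 26% unspent, it gives 81.4%, and that flask stands at 79.5%.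

The readings were computed for substances that don't exist; scatter was added.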